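## Retrosynthetic overview

1. Numbering: ring A = C1–C5 and C10, ring B = C5–C10; C1 carries the acyloxy group, C4 the carboxyl C15, C5 the methyl C14, C7 the acrolein unit, C8 is the ketone. Integric acid is cut back to its C15 tert-butyl ester. The C8 ketone comes from an allylic ethyl ether, the aldehyde from a C7 isopropenyl group, and the C1 ester from the alcohol and (2E,4S)-2,4-dimethyloct-2-enoic acid (auxiliary-controlled methylation, Wittig olefination).
2. Key disconnection, ring B: the C9=C10 olefin is flanked by the C5–C6 and C7–C8 bonds. A diene C5=C10–C9=C8(OEt) built on ring A and but-3-en-2-one as C6=C7 therefore give, by [4+2] cycloaddition, ring B with the olefin in place, the quaternary C5 with C14, and oxygen on C8.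
3. The diene comes from Suzuki coupling of a ring A alkenyl iodide with an (E)-2-ethoxyvinyl boronate. The cis C1-silyloxy/C4-ester iodide comes from catalyst-controlled reduction of a racemic α-iodo enone; ring A comes from tert-butyl acetoacetate and but-3-en-2-one.
4. Ring order: ring A (step 1), then ring B (step 6).

Key step: step 6

Remarks on the chemistry:
- The C15 carboxyl is carried as a tert-butyl ester. It survives fluoride and the oxidations and is released by acid at the end, so no base meets the enal/enone.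
- Ketone 5 is racemic and step 3 is catalyst-controlled, so only the cis diastereomer is carried on.
- Compounds 1, 2, 8, 13, 14 and 18 are taken as commercially available.

## Route

Step 1
Reactants: 1 tert-butyl 3-oxobutanoate; 2 but-3-en-2-one
Product: 4 tert-butyl 2-methyl-4-oxocyclohex-2-ene-1-carboxylate (racemic), via tert-butyl 2-acetyl-5-oxohexanoate 3 (not isolated)
Conditions: KOt-Bu (0.1 equiv), t-BuOH, 0 °C → rt; then pyrrolidine, AcOH (0.3 equiv each), 60 °C
Reagents that add atoms: none
Why: Base-catalysed Michael addition of the β-keto ester to the enone followed by amine-catalysed intramolecular aldol condensation (Robinson-type annulation) closes ring A as the conjugated cyclohexenone; the ester-bearing carbon (later C4) is formed racemic and is sorted in step 3.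

Step 2
Reactants: 4 tert-butyl 2-methyl-4-oxocyclohex-2-ene-1-carboxylate
Product: 5 tert-butyl 3-iodo-2-methyl-4-oxocyclohex-2-ene-1-carboxylate (racemic)
Conditions: I2 (2 equiv), pyridine/CH2Cl2 (1:1), 0 °C → rt, dark
Reagents that add atoms: iodine, II
Why: Electrophilic α-iodination of the enone with I2/pyridine puts iodine on the only vinylic carbon (later C10), through pyridine addition–elimination or through the dienol made available by the acidic hydrogen α to the ester; no stereocenter is formed.

Step 3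
Reactants: 5 tert-butyl 3-iodo-2-methyl-4-oxocyclohex-2-ene-1-carboxylate
Product: 6 tert-butyl (1S,4R)-4-hydroxy-3-iodo-2-methylcyclohex-2-ene-1-carboxylate (cis)
Conditions: (S)-2-methyl-CBS-oxazaborolidine (0.3 equiv), BH3·SMe2 (1 equiv), THF, −20 °C; MeOH quench; chromatographic separation of the cis alcohol
Reagents that add atoms: none
Why: Corey–Bakshi–Shibata reduction: with the iodoalkenyl carbon as the large and the ring CH2 as the small carbonyl substituent, the (S)-catalyst should give the 4R carbinol from both enantiomers of 5, so the 1S enantiomer gives cis alcohol 6 and the 1R enantiomer the trans diastereomer, which is removed by chromatography (at most half of 5 can end up as 6).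

Step 4
Reactants: 6 cis iodo alcohol
Product: 7 tert-butyl (1S,4R)-4-[(tert-butyldimethylsilyl)oxy]-3-iodo-2-methylcyclohex-2-ene-1-carboxylate
Conditions: TBSCl, imidazole, DMF, rt
Reagents that add atoms: tert-butyldimethylsilyl chloride, CC(C)(C)[Si](C)(C)Cl
Why: Silylation of the secondary allylic alcohol with TBSCl/imidazole; neither stereocenter is touched, and the bulky silyl ether later shields one face of the diene.

Step 5
Reactants: 7 silylated alkenyl iodide; 8 (E)-2-(2-ethoxyvinyl)-4,4,5,5-tetramethyl-1,3,2-dioxaborolane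
Product: 9 tert-butyl (1S,4R)-4-[(tert-butyldimethylsilyl)oxy]-3-[(E)-2-ethoxyethenyl]-2-methylcyclohex-2-ene-1-carboxylate
Conditions: PdCl2(dppf) (5 mol %), K3PO4 (3 equiv), 1,4-dioxane/H2O (9:1), 70 °C; chromatography on Et3N-treated silica
Reagents that add atoms: none
Why: Suzuki–Miyaura coupling of the alkenyl iodide with the (E)-alkenyl boronate goes with retention of olefin geometry and gives the E enol ether diene; the weak phosphate base should leave the stereocenter α to the tert-butyl ester untouched.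

Step 6
Reactants: 9 ethoxydiene; 2 but-3-en-2-one
Product: 10 tert-butyl (1S,4R,6S,7R,8aR)-7-acetyl-4-[(tert-butyldimethylsilyl)oxy]-6-ethoxy-8a-methyl-1,2,3,4,6,7,8,8a-octahydronaphthalene-1-carboxylate
Conditions: 2 (10 equiv), BHT (cat.), CH2Cl2, 12 kbar, 25 °C (thermal alternative: PhMe, sealed tube, 110 °C)
Reagents that add atoms: none
Why: A concerted but asynchronous normal-demand Diels–Alder reaction joins the 1-ethoxydiene C5=C10–C9=C8(OEt) to the enone C6=C7, the closest known reaction types being cycloadditions of 2-methyl-1-vinylcyclohexenes that create angular methyl groups and of 1-alkoxydienes with enones. Ring B is closed as a cyclohexene by intermolecular [4+2] annulation onto ring A, which forms C5–C6 and C7–C8 and leaves the olefin at C9=C10. The ethoxy donor on C8 puts the largest HOMO coefficient on C5, so C5 bonds to the CH2 terminus of the enone and the acetyl group ends up on C7 next to the ethoxy carbon. C5 is set by approach of the dienophile to the diene face opposite the cis C1 silyloxy and C4 ester groups, which leaves C14 cis to both; C8 follows from the same face and the E enol ether, and C7 from the endo position of the acetyl group, which puts it trans to C14 as in the target. The step needs regio-, facial and endo selectivity: the first two are secured by the ethoxy group and by the two cis substituents of ring A, whereas endo selectivity rests on secondary orbital overlap alone, so an exo isomer would have to be removed by chromatography. Because the inside methyl on C5 strains the s-cis conformer, the reaction is run under high pressure, whose large negative activation volume favours cycloaddition over polymerisation of the enone and over a 1,5-hydrogen shift from C14 to C8.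

Step 7
Reactants: 10 Diels–Alder adduct
Product: 11 tert-butyl (1S,4R,6S,7S,8aR)-4-[(tert-butyldimethylsilyl)oxy]-6-ethoxy-8a-methyl-7-(prop-1-en-2-yl)-1,2,3,4,6,7,8,8a-octahydronaphthalene-1-carboxylate
Conditions: Zn, CH2Br2, TiCl4 (reagent pre-formed in THF at 0–5 °C), CH2Cl2, 0 °C → rt
Reagents that add atoms: dibromomethane, BrCBr
Why: Takai–Lombardo methylenation with the non-basic zinc/titanium methylene reagent converts the methyl ketone into the isopropenyl group without enolisation, so the C7 stereocenter is kept and the β-ethoxy group is not eliminated; ester and silyl ether are inert.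

Step 8
Reactants: 11 isopropenyl silyl ether
Product: 12 tert-butyl (1S,4R,6S,7S,8aR)-6-ethoxy-4-hydroxy-8a-methyl-7-(prop-1-en-2-yl)-1,2,3,4,6,7,8,8a-octahydronaphthalene-1-carboxylate
Conditions: Bu4NF, THF, rt → 40 °C
Reagents that add atoms: none
Why: Fluoride cleavage of the silyl ether frees the C1 hydroxyl with retention; the tert-butyl ester is inert to fluoride and no base-sensitive group is present yet.

Step 9
Reactants: 13 (S)-4-benzyloxazolidin-2-one; 14 hexanoyl chloride
Product: 15 (S)-4-benzyl-3-hexanoyloxazolidin-2-one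
Conditions: n-BuLi, THF, −78 °C; then 14, −78 → 0 °C
Reagents that add atoms: none
Why: N-Acylation of the lithiated oxazolidinone attaches the chiral auxiliary; its stereocenter is not involved.

Step 10
Reactants: 15 N-hexanoyl oxazolidinone
Product: 16 (S)-4-benzyl-3-[(2S)-2-methylhexanoyl]oxazolidin-2-one
Conditions: NaN(SiMe3)2, THF, −78 °C; MeI, −78 °C
Reagents that add atoms: iodomethane, CI
Why: Evans asymmetric alkylation: the chelated Z sodium enolate is methylated on the face opposite the benzyl group, which should set the 2S configuration; a minor diastereomer would be removed by chromatography.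

Step 11
Reactants: 16 methylated imide
Product: 17 (S)-2-methylhexan-1-ol
Conditions: LiBH4, H2O (1 equiv), Et2O, 0 °C
Reagents that add atoms: none
Why: Reductive cleavage of the imide with LiBH4 releases the primary alcohol without touching the α-stereocenter and returns the auxiliary.

Step 12
Reactants: 17 (S)-2-methylhexan-1-ol; 18 ethyl 2-(triphenyl-λ5-phosphanylidene)propanoate
Product: 20 ethyl (2E,4S)-2,4-dimethyloct-2-enoate, via (S)-2-methylhexanal 19 (not isolated)
Conditions: PhI(OAc)2 (1.1 equiv), TEMPO (0.1 equiv), CH2Cl2, rt; then 18 (1.5 equiv), rt → 40 °C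
Reagents that add atoms: none
Why: One-pot oxidation of the primary alcohol and Wittig olefination with the stabilised ylide avoids handling the epimerisable α-branched aldehyde and should give the E trisubstituted enoate, as usual for stabilised ylides; the C4 stereocenter is carried over.

Step 13
Reactants: 20 ethyl (2E,4S)-2,4-dimethyloct-2-enoate
Product: 21 (2E,4S)-2,4-dimethyloct-2-enoic acid
Conditions: LiOH, THF/MeOH/H2O, rt; then 1 M HCl
Reagents that add atoms: lithium hydroxide, [Li+].[OH-] (oxygen of the new carboxyl OH)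
Why: Saponification of the ethyl ester; the stereocenter is γ to the carbonyl and should not epimerise under these conditions, and the E olefin is retained.

Step 14
Reactants: 12 C1 alcohol; 21 (2E,4S)-2,4-dimethyloct-2-enoic acid
Product: 23 tert-butyl (1S,4R,6S,7S,8aR)-4-{[(2E,4S)-2,4-dimethyloct-2-enoyl]oxy}-6-ethoxy-8a-methyl-7-(prop-1-en-2-yl)-1,2,3,4,6,7,8,8a-octahydronaphthalene-1-carboxylate, via mixed anhydride 22 (not isolated)
Conditions: 21, 2,4,6-Cl3C6H2COCl, Et3N, THF, rt; then 12, DMAP, PhMe, rt → 60 °C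
Reagents that add atoms: none
Why: Yamaguchi esterification through the mixed 2,4,6-trichlorobenzoic anhydride and DMAP acylates the hindered axial C1 hydroxyl with retention at C1; it is placed here, before the base-sensitive enal and ketone exist.

Step 15
Reactants: 23 C1 ester with C7 isopropenyl group
Product: 25 tert-butyl (1S,4R,6S,7S,8aR)-4-{[(2E,4S)-2,4-dimethyloct-2-enoyl]oxy}-6-ethoxy-8a-methyl-7-(3-oxoprop-1-en-2-yl)-1,2,3,4,6,7,8,8a-octahydronaphthalene-1-carboxylate, via allylic alcohol 24 (not isolated)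
Conditions: SeO2 (0.5 equiv), t-BuOOH (3 equiv), CH2Cl2, rt; filtration; then Dess–Martin periodinane, NaHCO3, CH2Cl2, 0 °C
Reagents that add atoms: tert-butyl hydroperoxide, CC(C)(C)OO (its oxygen is passed on through SeO2, O=[Se]=O)
Why: Allylic oxidation with catalytic SeO2 and t-BuOOH (ene reaction, then [2,3]-sigmatropic shift) should attack the methyl group of the 1,1-disubstituted olefin in preference to the methine C7–H, the hindered ring olefin and the electron-poor enoate, and Dess–Martin oxidation of the crude alcohol gives the enal without touching C7.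

Step 16
Reactants: 25 enal with C8 ethyl ether
Product: 26 tert-butyl (1S,4R,7S,8aR)-4-{[(2E,4S)-2,4-dimethyloct-2-enoyl]oxy}-8a-methyl-6-oxo-7-(3-oxoprop-1-en-2-yl)-1,2,3,4,6,7,8,8a-octahydronaphthalene-1-carboxylate
Conditions: DDQ (1.5 equiv), CH2Cl2/pH 7 buffer (10:1), 0 °C → rt
Reagents that add atoms: water, O
Why: DDQ oxidation of an allylic ether: hydride abstraction from C8–H (allylic and α to oxygen) gives an oxocarbenium ion conjugated to the C9=C10 olefin, as in DDQ cleavage of prenyl-type ethers, and water addition with loss of ethanol gives the enone; the C1 carbinol hydrogen is deactivated by its acyloxy group, and C7, now α to the ketone, already has the more stable configuration (side chain equatorial, trans to C14).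

Step 17
Reactants: 26 integric acid tert-butyl ester
Product: 27 integric acid
Conditions: CF3CO2H/CH2Cl2 (1:4), 0 °C
Reagents that add atoms: none
Why: Acidolysis of the tert-butyl ester (alkyl–oxygen cleavage through the tert-butyl cation) frees the acid under non-basic, non-nucleophilic conditions that the enal, the enone and the two other esters should tolerate; no stereocenter is involved.

## Compound list

1 | tert-butyl 3-oxobutanoate | CC(=O)CC(=O)OC(C)(C)C | starting material
2 | but-3-en-2-one | C=CC(C)=O | starting material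
3 | tert-butyl 2-acetyl-5-oxohexanoate (racemic, not isolated) | CC(=O)CCC(C(C)=O)C(=O)OC(C)(C)C | intermediate
4 | tert-butyl 2-methyl-4-oxocyclohex-2-ene-1-carboxylate (racemic) | CC1=CC(=O)CCC1C(=O)OC(C)(C)C | intermediate
5 | tert-butyl 3-iodo-2-methyl-4-oxocyclohex-2-ene-1-carboxylate (racemic) | CC1=C(I)C(=O)CCC1C(=O)OC(C)(C)C | intermediate
6 | tert-butyl (1S,4R)-4-hydroxy-3-iodo-2-methylcyclohex-2-ene-1-carboxylate | IC1=C(C)[C@@H](C(=O)OC(C)(C)C)CC[C@H]1O | intermediate
7 | tert-butyl (1S,4R)-4-[(tert-butyldimethylsilyl)oxy]-3-iodo-2-methylcyclohex-2-ene-1-carboxylate | IC1=C(C)[C@@H](C(=O)OC(C)(C)C)CC[C@H]1O[Si](C)(C)C(C)(C)C | intermediate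
8 | (E)-2-(2-ethoxyvinyl)-4,4,5,5-tetramethyl-1,3,2-dioxaborolane | CCO/C=C/B1OC(C)(C)C(C)(C)O1 | starting material
9 | tert-butyl (1S,4R)-4-[(tert-butyldimethylsilyl)oxy]-3-[(E)-2-ethoxyethenyl]-2-methylcyclohex-2-ene-1-carboxylate | CCO/C=C/C1=C(C)[C@@H](C(=O)OC(C)(C)C)CC[C@H]1O[Si](C)(C)C(C)(C)C | intermediate
10 | tert-butyl (1S,4R,6S,7R,8aR)-7-acetyl-4-[(tert-butyldimethylsilyl)oxy]-6-ethoxy-8a-methyl-1,2,3,4,6,7,8,8a-octahydronaphthalene-1-carboxylate | CC(=O)[C@@H]1C[C@@]2(C)C(=C[C@@H]1OCC)[C@H](O[Si](C)(C)C(C)(C)C)CC[C@@H]2C(=O)OC(C)(C)C | intermediate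
11 | tert-butyl (1S,4R,6S,7S,8aR)-4-[(tert-butyldimethylsilyl)oxy]-6-ethoxy-8a-methyl-7-(prop-1-en-2-yl)-1,2,3,4,6,7,8,8a-octahydronaphthalene-1-carboxylate | C=C(C)[C@@H]1C[C@@]2(C)C(=C[C@@H]1OCC)[C@H](O[Si](C)(C)C(C)(C)C)CC[C@@H]2C(=O)OC(C)(C)C | intermediate
12 | tert-butyl (1S,4R,6S,7S,8aR)-6-ethoxy-4-hydroxy-8a-methyl-7-(prop-1-en-2-yl)-1,2,3,4,6,7,8,8a-octahydronaphthalene-1-carboxylate | C=C(C)[C@@H]1C[C@@]2(C)C(=C[C@@H]1OCC)[C@H](O)CC[C@@H]2C(=O)OC(C)(C)C | intermediate
13 | (S)-4-benzyloxazolidin-2-one | O=C1OC[C@H](Cc2ccccc2)N1 | starting material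
14 | hexanoyl chloride | CCCCCC(Cl)=O | starting material
15 | (S)-4-benzyl-3-hexanoyloxazolidin-2-one | CCCCCC(=O)N1[C@@H](Cc2ccccc2)COC1=O | intermediate
16 | (S)-4-benzyl-3-[(2S)-2-methylhexanoyl]oxazolidin-2-one | O=C([C@@H](C)CCCC)N1[C@@H](Cc2ccccc2)COC1=O | intermediate
17 | (S)-2-methylhexan-1-ol | OC[C@@H](C)CCCC | intermediate
18 | ethyl 2-(triphenyl-λ5-phosphanylidene)propanoate | CCOC(=O)C(C)=P(c1ccccc1)(c1ccccc1)c1ccccc1 | starting material
19 | (S)-2-methylhexanal (not isolated) | O=C[C@@H](C)CCCC | intermediate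
20 | ethyl (2E,4S)-2,4-dimethyloct-2-enoate | CCOC(=O)/C(C)=C/[C@@H](C)CCCC | intermediate
21 | (2E,4S)-2,4-dimethyloct-2-enoic acid | OC(=O)/C(C)=C/[C@@H](C)CCCC | intermediate
22 | (2E,4S)-2,4-dimethyloct-2-enoic 2,4,6-trichlorobenzoic anhydride (not isolated) | O=C(OC(=O)/C(C)=C/[C@@H](C)CCCC)c1c(Cl)cc(Cl)cc1Cl | intermediate
23 | tert-butyl (1S,4R,6S,7S,8aR)-4-{[(2E,4S)-2,4-dimethyloct-2-enoyl]oxy}-6-ethoxy-8a-methyl-7-(prop-1-en-2-yl)-1,2,3,4,6,7,8,8a-octahydronaphthalene-1-carboxylate | C=C(C)[C@@H]1C[C@@]2(C)C(=C[C@@H]1OCC)[C@H](OC(=O)/C(C)=C/[C@@H](C)CCCC)CC[C@@H]2C(=O)OC(C)(C)C | intermediate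
24 | tert-butyl (1S,4R,6S,7S,8aR)-4-{[(2E,4S)-2,4-dimethyloct-2-enoyl]oxy}-6-ethoxy-7-(3-hydroxyprop-1-en-2-yl)-8a-methyl-1,2,3,4,6,7,8,8a-octahydronaphthalene-1-carboxylate (not isolated) | C=C(CO)[C@@H]1C[C@@]2(C)C(=C[C@@H]1OCC)[C@H](OC(=O)/C(C)=C/[C@@H](C)CCCC)CC[C@@H]2C(=O)OC(C)(C)C | intermediate
25 | tert-butyl (1S,4R,6S,7S,8aR)-4-{[(2E,4S)-2,4-dimethyloct-2-enoyl]oxy}-6-ethoxy-8a-methyl-7-(3-oxoprop-1-en-2-yl)-1,2,3,4,6,7,8,8a-octahydronaphthalene-1-carboxylate | C=C(C=O)[C@@H]1C[C@@]2(C)C(=C[C@@H]1OCC)[C@H](OC(=O)/C(C)=C/[C@@H](C)CCCC)CC[C@@H]2C(=O)OC(C)(C)C | intermediate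
26 | tert-butyl (1S,4R,7S,8aR)-4-{[(2E,4S)-2,4-dimethyloct-2-enoyl]oxy}-8a-methyl-6-oxo-7-(3-oxoprop-1-en-2-yl)-1,2,3,4,6,7,8,8a-octahydronaphthalene-1-carboxylate | C=C(C=O)[C@@H]1C[C@@]2(C)C(=CC1=O)[C@H](OC(=O)/C(C)=C/[C@@H](C)CCCC)CC[C@@H]2C(=O)OC(C)(C)C | intermediate
27 | integric acid, (1S,4R,7S,8aR)-4-{[(2E,4S)-2,4-dimethyloct-2-enoyl]oxy}-8a-methyl-6-oxo-7-(3-oxoprop-1-en-2-yl)-1,2,3,4,6,7,8,8a-octahydronaphthalene-1-carboxylic acid | C=C(C=O)[C@@H]1C[C@@]2(C)C(=CC1=O)[C@H](OC(=O)/C(C)=C/[C@@H](C)CCCC)CC[C@@H]2C(=O)O | target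

## Step count and risks

Total step count: 17. Longest linear sequence: 12 steps (steps 1–8 and 14–17, from 1); the side-chain branch (steps 9–13) joins in step 14.

Steps most likely to fail:

**Step 6 (Diels–Alder).** Bond formation at the fully substituted C5 terminus may be too slow, because the inside methyl disfavours the reactive s-cis conformer. Polymerisation of the enone, inverse-demand hetero-Diels–Alder addition of the enone (as an oxadiene) across the enol ether bond C8=C9, or loss of facial and endo selectivity could then take over. The fallback sets out from 9 and returns at 10. The dienophile is changed to the chelating 3-acryloyl-1,3-oxazolidin-2-one, activated by Yb(OTf)3 (10 mol %, CH2Cl2, 4 Å sieves, −20 °C → rt). This Lewis acid-catalysed cycloaddition should give, with the same regio-, facial and endo preferences, the N-acyl oxazolidinone adduct F1. Lithium ethanethiolate (EtSH, n-BuLi, THF, 0 °C) should cleave the imide to the S-ethyl thioester F2, and Me2CuLi (Et2O, −78 °C) should convert the thioester into methyl ketone 10.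

**Step 16 (DDQ oxidation at C8).** Hydride abstraction may be slow at a secondary ether carbon flanked by the acrolein-bearing C7 and an olefin that carries the acyloxy carbon C1. The oxocarbenium ion may also lose the C7 proton to a dienol ether that is oxidised further. The fallback avoids hydride abstraction by carrying the C8 oxygen as a silyl ether; it sets out from 9 and returns at 26.
- Mild hydrolysis of the enol ether (pyridinium p-toluenesulfonate, wet acetone, rt) should give the β,γ-unsaturated aldehyde F3.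
- Et3SiOTf/Et3N (CH2Cl2, −78 → 0 °C) should give the (E)-triethylsilyloxy diene F4, the E isomer being favoured by the bulky cyclohexenyl group.
- Cycloaddition with 2 as in step 6 should give the C8 triethylsilyloxy adduct F5, and methylenation as in step 7 the isopropenyl compound F6.
- Selective removal of the triethylsilyl group (pyridinium p-toluenesulfonate, MeOH, 0 °C) should give the C8 allylic alcohol F7, and MnO2 (CH2Cl2, rt) the enone F8.
- HF·pyridine (THF/pyridine, 0 °C → rt) should free the C1 alcohol F9, and Yamaguchi esterification with 21 as in step 14 should give the acylated enone F10.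
- Allylic oxidation as in step 15 (SeO2/t-BuOOH, then Dess–Martin periodinane), through the allylic alcohol F11, should give 26.

**Step 15 (SeO2 allylic oxidation).** The ene reaction may show poor site selectivity, with attack at C7–H or at the ring olefin, or may over-oxidise, in competition with oxidation of the methyl group. The fallback sets out from 23 and returns at 24, which is oxidised to 25 with Dess–Martin periodinane as in the second half of step 15. mCPBA (NaHCO3, CH2Cl2, 0 °C) should epoxidise the 1,1-disubstituted olefin, which is more accessible than the ring olefin flanked by two oxygen-bearing carbons and more electron-rich than the enoate, to give the epoxide F12 (both epimers at the new epoxide carbon are usable). Cp2TiCl (trivalent titanium, made from Cp2TiCl2 and Mn, THF, rt) should open the epoxide to the tertiary radical; trapping by a second equivalent and β-hydride elimination from the methyl group should give allylic alcohol 24.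

## Further compounds

F1 | step 6 | tert-butyl (1S,4R,6S,7R,8aR)-4-[(tert-butyldimethylsilyl)oxy]-6-ethoxy-8a-methyl-7-(2-oxo-1,3-oxazolidine-3-carbonyl)-1,2,3,4,6,7,8,8a-octahydronaphthalene-1-carboxylate | O=C1OCCN1C(=O)[C@@H]1C[C@@]2(C)C(=C[C@@H]1OCC)[C@H](O[Si](C)(C)C(C)(C)C)CC[C@@H]2C(=O)OC(C)(C)C
F2 | step 6 | tert-butyl (1S,4R,6S,7R,8aR)-4-[(tert-butyldimethylsilyl)oxy]-6-ethoxy-7-[(ethylsulfanyl)carbonyl]-8a-methyl-1,2,3,4,6,7,8,8a-octahydronaphthalene-1-carboxylate | CCSC(=O)[C@@H]1C[C@@]2(C)C(=C[C@@H]1OCC)[C@H](O[Si](C)(C)C(C)(C)C)CC[C@@H]2C(=O)OC(C)(C)C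
F3 | step 16 | tert-butyl (1S,4R)-4-[(tert-butyldimethylsilyl)oxy]-2-methyl-3-(2-oxoethyl)cyclohex-2-ene-1-carboxylate | O=CCC1=C(C)[C@@H](C(=O)OC(C)(C)C)CC[C@H]1O[Si](C)(C)C(C)(C)C
F4 | step 16 | tert-butyl (1S,4R)-4-[(tert-butyldimethylsilyl)oxy]-2-methyl-3-{(E)-2-[(triethylsilyl)oxy]ethenyl}cyclohex-2-ene-1-carboxylate | CC[Si](CC)(CC)O/C=C/C1=C(C)[C@@H](C(=O)OC(C)(C)C)CC[C@H]1O[Si](C)(C)C(C)(C)C
F5 | step 16 | tert-butyl (1S,4R,6S,7R,8aR)-7-acetyl-4-[(tert-butyldimethylsilyl)oxy]-8a-methyl-6-[(triethylsilyl)oxy]-1,2,3,4,6,7,8,8a-octahydronaphthalene-1-carboxylate | CC(=O)[C@@H]1C[C@@]2(C)C(=C[C@@H]1O[Si](CC)(CC)CC)[C@H](O[Si](C)(C)C(C)(C)C)CC[C@@H]2C(=O)OC(C)(C)C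
F6 | step 16 | tert-butyl (1S,4R,6S,7S,8aR)-4-[(tert-butyldimethylsilyl)oxy]-8a-methyl-7-(prop-1-en-2-yl)-6-[(triethylsilyl)oxy]-1,2,3,4,6,7,8,8a-octahydronaphthalene-1-carboxylate | C=C(C)[C@@H]1C[C@@]2(C)C(=C[C@@H]1O[Si](CC)(CC)CC)[C@H](O[Si](C)(C)C(C)(C)C)CC[C@@H]2C(=O)OC(C)(C)C
F7 | step 16 | tert-butyl (1S,4R,6S,7S,8aR)-4-[(tert-butyldimethylsilyl)oxy]-6-hydroxy-8a-methyl-7-(prop-1-en-2-yl)-1,2,3,4,6,7,8,8a-octahydronaphthalene-1-carboxylate | C=C(C)[C@@H]1C[C@@]2(C)C(=C[C@@H]1O)[C@H](O[Si](C)(C)C(C)(C)C)CC[C@@H]2C(=O)OC(C)(C)C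
F8 | step 16 | tert-butyl (1S,4R,7S,8aR)-4-[(tert-butyldimethylsilyl)oxy]-8a-methyl-6-oxo-7-(prop-1-en-2-yl)-1,2,3,4,6,7,8,8a-octahydronaphthalene-1-carboxylate | C=C(C)[C@@H]1C[C@@]2(C)C(=CC1=O)[C@H](O[Si](C)(C)C(C)(C)C)CC[C@@H]2C(=O)OC(C)(C)C
F9 | step 16 | tert-butyl (1S,4R,7S,8aR)-4-hydroxy-8a-methyl-6-oxo-7-(prop-1-en-2-yl)-1,2,3,4,6,7,8,8a-octahydronaphthalene-1-carboxylate | C=C(C)[C@@H]1C[C@@]2(C)C(=CC1=O)[C@H](O)CC[C@@H]2C(=O)OC(C)(C)C
F10 | step 16 | tert-butyl (1S,4R,7S,8aR)-4-{[(2E,4S)-2,4-dimethyloct-2-enoyl]oxy}-8a-methyl-6-oxo-7-(prop-1-en-2-yl)-1,2,3,4,6,7,8,8a-octahydronaphthalene-1-carboxylate | C=C(C)[C@@H]1C[C@@]2(C)C(=CC1=O)[C@H](OC(=O)/C(C)=C/[C@@H](C)CCCC)CC[C@@H]2C(=O)OC(C)(C)C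
F11 | step 16 | tert-butyl (1S,4R,7S,8aR)-4-{[(2E,4S)-2,4-dimethyloct-2-enoyl]oxy}-7-(3-hydroxyprop-1-en-2-yl)-8a-methyl-6-oxo-1,2,3,4,6,7,8,8a-octahydronaphthalene-1-carboxylate | C=C(CO)[C@@H]1C[C@@]2(C)C(=CC1=O)[C@H](OC(=O)/C(C)=C/[C@@H](C)CCCC)CC[C@@H]2C(=O)OC(C)(C)C
F12 | step 15 | tert-butyl (1S,4R,6S,7R,8aR)-4-{[(2E,4S)-2,4-dimethyloct-2-enoyl]oxy}-6-ethoxy-8a-methyl-7-(2-methyloxiran-2-yl)-1,2,3,4,6,7,8,8a-octahydronaphthalene-1-carboxylate (epimers at the oxirane carbon) | CC1(CO1)[C@@H]1C[C@@]2(C)C(=C[C@@H]1OCC)[C@H](OC(=O)/C(C)=C/[C@@H](C)CCCC)CC[C@@H]2C(=O)OC(C)(C)C
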